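The 20-methylhenicosyl chain (C1 = OCH2) is disconnected at C12–C13 and C16–C17. Its four consecutive unsubstituted methylenes C13–C16 are drawn from the four ring carbons of thiophene, whose sulfur is later excised with Raney nickel. In one flask thiophene is α-lithiated and alkylated with TBS-protected 12-bromododecanol (C1–C12), then lithiated at the other α-carbon and alkylated with 1-bromo-4-methylpentane (C17–C21 plus the C20 methyl), so the key step forms both C–C bonds and completes the carbon chain. Desulfurisation, direct silyl ether-to-bromide exchange and bicarbonate-mediated esterification of unprotected 2,3-dihydroxybenzoic acid, whose benzene ring is never touched, complete the target.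

Key step: step 2

Remark: the target has no stereocentre and no stereogenic double bond, so it is one achiral compound and no step needs stereocontrol; its alcohol part is 20-methylhenicosyl (nineteen CH2 groups between the oxygen and the isopropyl end), and locants C1–C21 count from the OCH2 carbon.

Step 1
Reactants: 1 12-bromododecan-1-ol
Product: 2 (12-bromododecyloxy)(tert-butyl)dimethylsilane
Conditions: TBSCl (1.1 equiv), imidazole (1.5 equiv), CH2Cl2, 0 °C → rt
Reagents that add atoms: tert-butyldimethylsilyl chloride (TBSCl), CC(C)(C)[Si](C)(C)Cl
Why: Imidazole-promoted silylation of a primary alcohol is fast at room temperature and leaves the primary bromide untouched, so the oxygen is masked against the organolithium chemistry that follows.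

Step 2
Reactants: 3 thiophene; 2 (12-bromododecyloxy)(tert-butyl)dimethylsilane; 4 1-bromo-4-methylpentane
Product: 8 tert-butyldimethyl{12-[5-(4-methylpentyl)thiophen-2-yl]dodecyloxy}silane, via 2-thienyllithium 5 (not isolated), via 2-(12-silyloxydodecyl)thiophene 6 (not isolated), via 5-lithio-2-(12-silyloxydodecyl)thiophene 7 (not isolated)
Conditions: 3 (1.3 equiv), n-BuLi (1.2 equiv), THF, −78 → 0 °C; 2 (1.0 equiv), DMPU, 0 °C → rt; n-BuLi (1.3 equiv), −78 → −30 °C; 4 (2.0 equiv), −30 °C → rt
Reagents that add atoms: none
Why: n-BuLi removes an acidic α-proton of thiophene to give 5, whose sp2 carbanion displaces bromide from the primary carbon of 2 by SN2 (DMPU loosens the aggregates) and forms C12–C13; the resulting 6 has a single α-proton left, which the second charge of n-BuLi removes to give 7, and SN2 on 4 then forms C16–C17. The closest known reaction type is the α-lithiation and alkylation of thiophenes with primary alkyl bromides, used for chain building ahead of reductive desulfurisation. No ring is closed and no stereocentre is created. The step needs site selectivity (α over β ring positions and over the side-chain CH2) and a fixed order of the two electrophiles: the first follows from the acidity of the α C–H bonds, the second from adding one charge of base and one bromide at a time. Keeping 5 in excess over 2 ensures that no 2 is left when the second base is added and suppresses symmetrical dialkylation, because thiophene is more acidic than its 2-alkyl derivative; surplus 5 ends up as volatile, oxygen-free 4-methylpentylthiophenes that are readily removed. The TBS ether and the unactivated alkyl chains are inert to the lithium reagents at these temperatures.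

Step 3
Reactants: 8 tert-butyldimethyl{12-[5-(4-methylpentyl)thiophen-2-yl]dodecyloxy}silane
Product: 9 tert-butyldimethyl[(20-methylhenicosyl)oxy]silane
Conditions: Raney Ni (W-2, large excess, washed neutral), H2 (balloon), EtOH–THF, 60 °C
Reagents that add atoms: none
Why: Raney nickel reductive desulfurisation cleaves both C–S bonds of the 2,5-dialkylthiophene and saturates the four former ring carbons to the methylenes C13–C16, while the silyl ether has no reducible group; any alcohol freed by adventitious desilylation would still converge on 10 in step 4.

Step 4
Reactants: 9 tert-butyldimethyl[(20-methylhenicosyl)oxy]silane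
Product: 10 1-bromo-20-methylhenicosane
Conditions: Ph3PBr2 (1.3 equiv), CH2Cl2, 0 °C → rt
Reagents that add atoms: triphenylphosphine dibromide, BrP(Br)(c1ccccc1)(c1ccccc1)c1ccccc1
Why: In this direct silyl ether-to-bromide exchange (an Appel-type deoxybromination) the ether oxygen attacks the bromophosphonium centre, the silyl group leaves as its bromide, and bromide displaces triphenylphosphine oxide from the unhindered primary carbon by SN2, so no separate desilylation is needed.

Step 5
Reactants: 10 1-bromo-20-methylhenicosane; 11 2,3-dihydroxybenzoic acid
Product: 13 gentiside A (20-methylhenicosyl 2,3-dihydroxybenzoate), via potassium 2,3-dihydroxybenzoate 12 (not isolated)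
Conditions: 11 (2 equiv), KHCO3 (2 equiv), DMF, rt; then 10 (1 equiv), KI (0.1 equiv), DMF–THF, 60 °C, Ar
Reagents that add atoms: none
Why: In this chemoselective carboxylate O-alkylation (SN2 ester synthesis) bicarbonate deprotonates only the carboxylic acid (pKa about 3) and leaves both phenols (pKa about 10 and higher) protonated, so carboxylate 12 is the only competent nucleophile towards the primary bromide, iodide catalysis (Finkelstein) speeds the displacement, and exclusion of air protects the catechol.

Compound list
1 | 12-bromododecan-1-ol | OCCCCCCCCCCCCBr | starting material
2 | (12-bromododecyloxy)(tert-butyl)dimethylsilane | CC(C)(C)[Si](C)(C)OCCCCCCCCCCCCBr | intermediate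
3 | thiophene | c1ccsc1 | starting material
4 | 1-bromo-4-methylpentane | CC(C)CCCBr | starting material
5 | 2-thienyllithium (thiophen-2-yllithium) | [Li]c1cccs1 | intermediate
6 | tert-butyldimethyl[12-(thiophen-2-yl)dodecyloxy]silane | CC(C)(C)[Si](C)(C)OCCCCCCCCCCCCc1cccs1 | intermediate
7 | {5-[12-(tert-butyldimethylsilyloxy)dodecyl]thiophen-2-yl}lithium | CC(C)(C)[Si](C)(C)OCCCCCCCCCCCCc1ccc([Li])s1 | intermediate
8 | tert-butyldimethyl{12-[5-(4-methylpentyl)thiophen-2-yl]dodecyloxy}silane | CC(C)CCCc1ccc(CCCCCCCCCCCCO[Si](C)(C)C(C)(C)C)s1 | intermediate
9 | tert-butyldimethyl[(20-methylhenicosyl)oxy]silane | CC(C)CCCCCCCCCCCCCCCCCCCO[Si](C)(C)C(C)(C)C | intermediate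
10 | 1-bromo-20-methylhenicosane | CC(C)CCCCCCCCCCCCCCCCCCCBr | intermediate
11 | 2,3-dihydroxybenzoic acid | OC(=O)c1cccc(O)c1O | starting material
12 | potassium 2,3-dihydroxybenzoate | [K+].[O-]C(=O)c1cccc(O)c1O | intermediate
13 | gentiside A (20-methylhenicosyl 2,3-dihydroxybenzoate) | CC(C)CCCCCCCCCCCCCCCCCCCOC(=O)c1cccc(O)c1O | target

Total step count: 5
Longest linear sequence: 5 steps (1 → 2 → 8 → 9 → 10 → 13); 3, 4 and 11 are bought and used as such.

Steps most likely to fail

Step 2. The second alkylation may stop short: part of lithio species 7 can be reprotonated (elimination on 4, adventitious proton sources), or the second charge of base may be lost to the cosolvent. This would leave monoalkylated material that is hard to separate and would end in a chain six carbons short. Lithium–hydrogen exchange during the first stage could also lead to symmetrical dialkylation. Fallback, setting out from 6 and coming back at 8: the sequence is stopped after the first alkylation and 6 is isolated. Bromination with NBS in DMF at 0 °C in the dark should give [12-(5-bromothiophen-2-yl)dodecyloxy](tert-butyl)dimethylsilane F1 by electrophilic substitution at the one free α-position. (4-Methylpentyl)magnesium bromide F2, made from 4 and magnesium in THF, is then coupled with F1 under Ni(dppp)Cl2 catalysis (Kumada coupling, THF, rt → 50 °C). C16–C17 is thus made by cross-coupling instead of SN2 of a lithiothiophene, and the product is 8.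

Step 5. The free catechol may interfere: competing O-alkylation of a phenol, air oxidation of the catechol under basic conditions, or sluggish displacement because the long-chain bromide dissolves poorly in DMF. Fallback, setting out from 11 and 10 and coming back at 13: 11 is perbenzylated (BnBr, K2CO3, DMF, 60 °C) to benzyl 2,3-bis(benzyloxy)benzoate F3. The benzyl ester is saponified (NaOH, MeOH–THF–H2O, then HCl) to 2,3-bis(benzyloxy)benzoic acid F4. The caesium salt of F4 is alkylated with 10 (Cs2CO3, DMF–THF, 60 °C) to 20-methylhenicosyl 2,3-bis(benzyloxy)benzoate F5, with no free phenol present during C–O bond formation. Hydrogenolysis (H2, Pd/C, EtOAc–THF, rt) then frees the catechol and gives 13.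

Step 4. The exchange at the hindered silyl ether may be slow or stall at a mixture of silyl ether, alcohol and bromide. Fallback, setting out from 9 and coming back at 10: fluoride-driven desilylation (TBAF, THF, rt) should give 20-methylhenicosan-1-ol F6, which is converted by Appel bromination (CBr4, PPh3, CH2Cl2, 0 °C → rt) into 10.

Further compounds
F1 | step 2 | [12-(5-bromothiophen-2-yl)dodecyloxy](tert-butyl)dimethylsilane | CC(C)(C)[Si](C)(C)OCCCCCCCCCCCCc1ccc(Br)s1
F2 | step 2 | (4-methylpentyl)magnesium bromide | CC(C)CCC[Mg]Br
F3 | step 5 | benzyl 2,3-bis(benzyloxy)benzoate | O=C(OCc1ccccc1)c1cccc(OCc2ccccc2)c1OCc1ccccc1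
F4 | step 5 | 2,3-bis(benzyloxy)benzoic acid | OC(=O)c1cccc(OCc2ccccc2)c1OCc1ccccc1
F5 | step 5 | 20-methylhenicosyl 2,3-bis(benzyloxy)benzoate | CC(C)CCCCCCCCCCCCCCCCCCCOC(=O)c1cccc(OCc2ccccc2)c1OCc1ccccc1
F6 | step 4 | 20-methylhenicosan-1-ol | CC(C)CCCCCCCCCCCCCCCCCCCO
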